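All runs are simulated with made-up constants; the scatter is artificial.

You have no constants for this flask, so whatever you carry must be read from the earlier runs.

| flask | substrate | capture agent | free catalyst | impurity | remark | time |
|---|---|---|---|---|---|---|
| beta | 0.092 M | 6.6 mM | 0.46 mM | 0.42 mM | run made earlier |  |
| theta | 0.092 M | 19 mM | 0.46 mM | 0.42 mM | run made earlier |  |
| delta | 0.092 M | 4.6 mM | 1.1 mM | 0.42 mM | run made earlier |  |
| larch | 0.092 M | 15.0 mM | 2.0 mM | 0.42 mM |  | 1.5 min |
| birch | 0.092 M | 4.60 mM | 0.46 mM | 0.42 mM |  | 5.0 min |

- beta (time / min: target / %, substrate / %): 0.333: 3.1, 97.9; 0.833: 2.7, 96.7; 1.50: 3.7, 93.8; 2.50: 3.7, 94.1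
- theta (time / min: target / %, substrate / %): 0.333: 0.8, 99.1; 0.833: 3.6, 97.9; 1.50: 4.8, 95.4; 2.50: 1.3, 94.0
- delta (time / min: target / %, substrate / %): 0.667: 13.6, 83.2; 1.33: 20.3, 76.1; 2.00: 26.4, 66.4; 2.50: 26.0, 61.3

(scatter of a reading: 1 percentage point)

- the flask that ends with the higher amount of target, in percent of the substrate charged, or "neither" when 2 percentage points or less lies between them (larch / birch / neither)
- final target, as a percentage of the substrate charged, in larch
- final target, as a percentage of the substrate charged, in birch



One thing looks wrong at first. From beta to delta the charged [free catalyst] rises 2.39 times, yet the substrate lost by 2.50 min rises 6.56 times. Capture agent differs too, but the last substrate readings of beta and theta, charged with 6.6 mM and 19 mM of it, are 94.1% and 94.0%. A subtraction goes the right way. Take charged [free catalyst] minus charged [impurity], which is 0.680 mM in delta, and call it the working catalyst, on the view that impurity removes its own amount of catalyst. Beta has 0.0400 mM, a ratio of 17.0. That overshoots the readings, so I use the rule on flasks well above the impurity.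

Treat substrate loss as pseudo-first-order, with a rate constant proportional to working catalyst. Delta's last reading gives 0.196 min⁻¹. Larch has 1.58 mM, so my substrate lost by 1.5 min is 49.5%.

I take target to leak away as well. Delta's gap between substrate lost and target, 12.7%, set against half its last target over the run, gives a leak of 0.391 min⁻¹. Counting larch's mean target as half its final one, a first pass gives 35.0%. Putting that back in gives 39.2%.

Birch has 0.0400 mM, the same as beta, whose last target reading is 3.7%, so I expect larch to lead.

The forecast says larch, with 31% (22% to 40%) in larch and 3% (1% to 6.5%) in birch, since the rate “tracks catalyst left after the impurity removes about 0.42 mM”. Its larch figure is lower than mine.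

The flasks give larch as the winner, with 36.2% in larch and 3.67% in birch.

    substrate + free catalyst → catalyst intermediate (k = 5.70 L mol⁻¹ s⁻¹)
    catalyst intermediate → free catalyst + target (k = 9.10 s⁻¹)
    free catalyst + impurity → spent catalyst (k = 260 L mol⁻¹ s⁻¹)
    catalyst intermediate + capture agent → trapped intermediate (k = 9.30 L mol⁻¹ s⁻¹)
    target ⇌ isomer of the product (K = 7.90, k = 0.00410 s⁻¹)

In larch at 1.50 min, substrate stands at 54.7% against my 50.5%, and spent catalyst is 0.420 mM, the amount the subtraction took off. A neighbour of larch, charged with 5.00 mM of free catalyst and read at the same time, has a working catalyst of 4.58 mM. The same reckoning leaves 13.8% of the substrate. Its first pass gives 60.9% target, and going round once more gives 68.3%. That flask holds 14.8% substrate and 66.2% target.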